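**One step.** In a one-step world a single pace would carry the starting material to target. The beta run levels off at 53%, however, so a second capture takes the rest, at odds of 1.13 for target.

in all of them: starting material 0.050 M
- beta: first nucleophile 0.050 M; second nucleophile 0.045 M; protic impurity 1 mM; run made earlier
- epsilon: first nucleophile 0.050 M; second nucleophile 0.045 M; protic impurity 1.5 mM; run made earlier
- larch: first nucleophile 0.0500 M; second nucleophile 0.0450 M; protic impurity 1.00 mM; one stirred flow tank at steady state, fed with the mixture as stated, mean residence time 25 h
- alder: first nucleophile 0.0500 M; second nucleophile 0.0450 M; protic impurity 1.00 mM; a closed flask charged with all of it at once and left for 25 h; time 25 h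
- cedar: first nucleophile 0.0500 M (fed, over 12.5 h); second nucleophile 0.0450 M; protic impurity 1.00 mM; all but first nucleophile at the start; first nucleophile goes in evenly over 12.5 h, the run ends at 25 h; time 25 h
- elm: first nucleophile 0.0500 M; second nucleophile 0.0450 M (fed, over 12.5 h); protic impurity 1.00 mM; all but second nucleophile at the start; second nucleophile goes in evenly over 12.5 h, the run ends at 25 h; time 25 h

| run | time / h | target / % |
|---|---|---|
| beta | 2.00 | 29 |
| beta | 5.00 | 43 |
| beta | 10.0 | 52 |
| beta | 25.0 | 53 |
| epsilon | 0.333 | 4 |
| epsilon | 0.833 | 13 |
| epsilon | 1.50 | 23 |
| epsilon | 2.50 | 31 |

(standard deviation of a reading: 1.5 percentage points)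

* order of the set-ups by the amount of target at the outlet or at the end, in percent of the starting material put in, highest first (larch / alder / cedar / elm)
* amount of target at the outlet or at the end, in percent of the starting material put in, larch
* amount of target at the outlet or at the end, in percent of the starting material put in, alder
* amount of target at the outlet or at the end, in percent of the starting material put in, cedar
* amount of target at the outlet or at the end, in percent of the starting material put in, elm

- the stated concentrations are those of everything mixed, before any reaction; amounts are the same in each set-up
- what may be going on: starting material <-> intermediate; first nucleophile + intermediate -> target; second nucleophile + intermediate -> other capture product; second nucleophile + protic impurity -> quenched reagent; first nucleophile <-> dormant form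
- the feed brings no volume worth counting
- the earlier runs were made in a closed, stirred flask

**What matters.** The protic impurity is 2.22% of the second nucleophile's charge, so it can take hardly any of that nucleophile away from the capture. The plateau passes its 1.5 percentage points scatter straight to alder. The pace matters unevenly: at half the pace I read below, alder would keep 1.55% unreacted, but larch 19.3%. In the fed flasks it says when the capturing happens.

**Decade time.** The beta reading at 5.00 h gives 0.334 h⁻¹, hence 6.90 h, the decade time, the hours in which the fraction of starting material left falls by a factor of 10. The same curve gives 30.0% at 2.50 h, and the epsilon run, with more impurity, reads 31%.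

**My reckoning.** Alder runs 3.63 decades, so I put it at 53%. Larch leaves 10.7% unreacted, giving 47.3%. The feed spans 1.81 decades, leaving 1.54% by this reckoning, so I place the capture during the feed. Take the fed nucleophile at half its charge over that window. Elm's odds then double, giving 69.3%, and cedar's halve, giving 36.1%.

**Forecast, result.** The forecast says elm > alder > larch > cedar, with larch 47.5%, alder 53%, cedar 28% and elm 78%, its ground for elm being that “the first nucleophile dominates early”; it sets elm higher and cedar lower than I do. The flasks give elm > alder > larch > cedar: larch 46.3%, alder 54.8%, cedar 34.3%, elm 71.4%.

    starting material ⇌ intermediate (K = 0.0810, k = 0.00580 min⁻¹)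
    first nucleophile + intermediate → target (k = 17.0 M⁻¹ min⁻¹)
    second nucleophile + intermediate → other capture product (k = 6.40 M⁻¹ min⁻¹)
    second nucleophile + protic impurity → quenched reagent (k = 0.120 M⁻¹ min⁻¹)
    first nucleophile ⇌ dormant form (K = 2.00, k = 0.00720 min⁻¹)

**Falling back.** Elm holds 3.91% starting material at 12.5 h. My 6.90 h would take that to 0.0602% by 25.0 h, but elm holds 0.126%. At 2.37 h in elm, intermediate falls back at 0.35 of the rate at which it goes on, and over the whole run elm's decade time is 8.62 h. The neighbour of elm with 0.020 M of first nucleophile ends with more starting material, 0.903%, which over its whole run is a decade time of 12.2 h.

(The readings were generated by integration with made-up constants; scatter was added.)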